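In the noon flask triple product has a half-life of 2.5 h under step 4, shorter than the 25 h of the bis adduct that feeds it, with the other concentrations as charged.

    starting material + partner → mono adduct + by-product (k1 = 6.44 × 10⁻⁴ M⁻¹ min⁻¹)
    partner + mono adduct → bis adduct + by-product (k2 = 0.00101 M⁻¹ min⁻¹)
    partner + bis adduct → triple product + by-product (k3 = 7.78 × 10⁻⁴ M⁻¹ min⁻¹)
    partner + triple product → over-reaction product (k4 = 0.00783 M⁻¹ min⁻¹)
    starting material + by-product ⇌ idle adduct, settled at all times (K5 = 3.3 M⁻¹)

all flasks: partner 0.600 M
- noon: starting material 0.50 M; time 10 h; everything together in a closed stirred flask, run for 10 h
- midnight: starting material 0.50 M; one stirred flow tank at steady state, fed with the mixture as stated, mean residence time 10 h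
- summer: starting material 0.50 M (fed, over 8.00 h); time 10 h; a stirred flask in which starting material is dosed at a steady rate over 8.00 h without added volume, worked up at 10 h
- dawn: starting material 0.50 M; a single well-mixed tank run continuously and read at steady state, 30.0 h in it on average

* the set-up with the highest share of triple product in all that became triple product or over-reaction product, at the outlet or at the end ("none" if the first two lie within 2 percentage points) (noon / midnight / summer / dawn / none)
* share of triple product in all that became triple product or over-reaction product, at the outlet or at the end, noon
* share of triple product in all that became triple product or over-reaction product, at the outlet or at the end, midnight
* share of triple product in all that became triple product or over-reaction product, at the outlet or at the end, summer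
* share of triple product in all that became triple product or over-reaction product, at the outlet or at the end, dawn

- amounts and yields of by-product count idle adduct too
- the stated concentrations are those of everything mixed, before any reaction; amounts are the same in each set-up
- the feed brings no volume worth counting
- run time (noon): 10 h

I begin with the midnight tank, where a balance is exact. Over-reaction product leaves by the outlet, and triple product feeds it by step 4, which is pseudo-first-order at the tank's steady partner. So over-reaction product over triple product equals the constant of step 4 times the partner in the tank times the residence time, and the share is one over one plus that ratio. With partner as charged the product is 2.82. I call this the burn number, the constant of step 4 times charged partner times residence time, and multiply it by the fraction of partner still present. At full partner the share is 26.2%.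

Now I reckon the partner left in the midnight tank. Step 1 at charged partner leaves a fraction 0.812 of the starting material, and a mono adduct goes on by step 2 with chance 0.267. Counting those two steps, that takes partner equal to 0.238 of the starting-material charge, leaves 0.801 of the partner, and gives a share of 30.7%.

The weak link is the free starting material. The constant of step 5 times the free starting material is 1.34, so idle adduct holds 0.573 of the by-product, which is 0.136 of the starting-material charge. Reckoned again, free starting material is 0.728, partner left is 0.857, and I commit to 29.3%.

For noon, the run is shorter than the first steps' half-lives, so I let births of triple product grow with the square of time. I have no partner fraction of its own for the noon flask, so I borrow the one reckoned for the midnight tank. Weighting each birth by its survival to the end, at burn number 2.42, gives 60.1%.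

The forecast says summer, with noon 57%, midnight 29.6%, summer 61% and dawn 15.5%, holding that “the share depends on how recently it was made”. My noon stands above its figure, and my midnight a little below its figure.

The simulation gives summer 62.4%, the highest, then noon 57.2%, midnight 29.7% and dawn 15.5%. Neither batch flask has come to rest: at 100 h noon falls to 15.1% and summer to 15.3%. The midnight tank at ten times the residence time gives 8.57%. Read through the burn number, partner left is 0.839 at midnight, 0.647 at dawn, and 0.378 in that longer tank.

(Its constants are assumed, and the outcome is calculated.)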